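**Retrosynthetic overview**
1. Target 12 ⇐ global hydrogenolysis of penta-O-benzyl ester 11 ⇐ flavan-3-one 8, by face-selective hydride reduction with acylation of the alkoxide in the same flask (sets C3, cis to the aryl group).
2. Ring C of 8 ⇐ C4–C4a bond: an α-oxo gold carbene (enolonium equivalent, made by oxidising a terminal alkyne) is captured by the symmetric, phloroglucinol-type ring A of aryl propargyl ether 6, joining two carbons that are both normally nucleophilic.
3. 6 ⇐ Mitsunobu inversion of (R)-propargylic alcohol 4 with phenol 5 (forms C2–O1); 4 ⇐ catalytic asymmetric alkynylation of aldehyde 1 (sets C2).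
4. Ring order: rings A and B are bought; ring C is closed last, in the key step.

Assumption: the antipode named for each chiral ligand or catalyst is taken to be the one that gives the configuration drawn; if a first run shows the opposite sense, its mirror image is used and nothing else changes.

**Step 1**
Reactants: 1 3,4-bis(benzyloxy)benzaldehyde; 2 trimethylsilylacetylene
Product: 4 (R)-1-[3,4-bis(benzyloxy)phenyl]prop-2-yn-1-ol, via silylated carbinol 3 (not isolated)
Conditions: Me2Zn (3 equiv), (R,R)-ProPhenol [2,6-bis{[(R)-2-(hydroxydiphenylmethyl)pyrrolidin-1-yl]methyl}-4-methylphenol] (10 mol%), Ph3PO (20 mol%), toluene, 4 °C; then MeOH, K2CO3, rt; aq NH4Cl work-up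
Reagents that add atoms: none
Why: Trost asymmetric alkynylation, in which the alkynylzinc is delivered to one aldehyde face inside the chiral dinuclear divalent-zinc ProPhenol pocket and sets the carbinol centre, followed by methoxide protodesilylation (same geometry; the descriptor changes from S in 3 to R in 4 only because silicon raises the alkyne priority).

**Step 2**
Reactants: 4 (R)-1-[3,4-bis(benzyloxy)phenyl]prop-2-yn-1-ol; 5 3,5-bis(benzyloxy)phenol
Product: 6 (S)-1-[3,4-bis(benzyloxy)phenyl]prop-2-yn-1-yl 3,5-bis(benzyloxy)phenyl ether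
Conditions: PPh3, DIAD, toluene, −20 °C to 0 °C
Reagents that add atoms: none
Why: Mitsunobu etherification, in which the phenol displaces the alkoxyphosphonium by SN2 with inversion to give the S ether (the geometry of C2 in the flavan), with non-polar solvent and low temperature used to suppress ionisation of the benzylic-propargylic centre.

**Step 3**
Reactants: 6 (S)-1-[3,4-bis(benzyloxy)phenyl]prop-2-yn-1-yl 3,5-bis(benzyloxy)phenyl ether
Product: 8 (2R)-5,7-bis(benzyloxy)-2-[3,4-bis(benzyloxy)phenyl]chroman-3-one, via α-oxo gold carbene 7 (not isolated)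
Conditions: (Me4tBuXPhos)AuNTf2 (5 mol%), 2,6-dichloropyridine N-oxide (1.5 equiv), ClCH2CH2Cl, 0 °C to rt
Reagents that add atoms: 2,6-dichloropyridine N-oxide, [O-][n+]1c(Cl)cccc1Cl
Why: Gold-catalysed oxidative cyclisation of an aryl propargyl ether (Zhang-type chroman-3-one synthesis): the N-oxide adds to the alkyne activated by monovalent gold at its internal carbon and, after N–O cleavage, leaves carbene 7, whose electrophilic terminal carbon (C4) is attacked intramolecularly (Friedel–Crafts) by ring A at either of its two equivalent ortho carbons to close ring C; this extends the known reaction to an α-aryl, enantioenriched ether whose C2 centre takes no part and is carried through (descriptor R in 8 because C3 now outranks the aryl group).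

**Step 4**
Reactants: 8 (2R)-5,7-bis(benzyloxy)-2-[3,4-bis(benzyloxy)phenyl]chroman-3-one; 9 4-(benzyloxy)benzoyl chloride
Product: 11 (2R,3R)-5,7-bis(benzyloxy)-2-[3,4-bis(benzyloxy)phenyl]chroman-3-yl 4-(benzyloxy)benzoate, via lithium alkoxide 10 (not isolated)
Conditions: LiBH(s-Bu)3 (1.1 equiv), LiBr (5 equiv), THF, −78 °C; then 9 (2 equiv), DMAP (0.3 equiv), −78 °C to rt; pH 7 buffer work-up
Reagents that add atoms: none
Why: Substrate-controlled reduction by a bulky borohydride, which delivers hydride to the ketone face opposite the C2 aryl group so the C3 oxygen ends cis to it (3R, as established for this ketone in the catechin to epicatechin series), followed by reductive acylation, in which the lithium alkoxide is trapped by the acid chloride under DMAP catalysis.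

**Step 5**
Reactants: 11 (2R,3R)-5,7-bis(benzyloxy)-2-[3,4-bis(benzyloxy)phenyl]chroman-3-yl 4-(benzyloxy)benzoate
Product: 12 epicatechin 3-O-p-hydroxybenzoate, (2R,3R)-2-(3,4-dihydroxyphenyl)-5,7-dihydroxychroman-3-yl 4-hydroxybenzoate
Conditions: H2 (1 atm), Pd(OH)2/C, THF/MeOH 1:1, rt
Reagents that add atoms: none
Why: Catalytic hydrogenolysis removes the five O-benzyl ethers, while the alkyl benzoate at the non-benzylic C3 and the cyclic C2–O1 ether survive under these mild conditions, as in benzyl-protected catechin gallates, and neither stereocentre is touched.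

**Compound list**
1 | 3,4-bis(benzyloxy)benzaldehyde | O=Cc1ccc(OCc2ccccc2)c(OCc2ccccc2)c1 | starting material
2 | trimethylsilylacetylene | C#C[Si](C)(C)C | starting material
3 | (S)-1-[3,4-bis(benzyloxy)phenyl]-3-(trimethylsilyl)prop-2-yn-1-ol | C[Si](C)(C)C#C[C@@H](O)c1ccc(OCc2ccccc2)c(OCc2ccccc2)c1 | intermediate (not isolated)
4 | (R)-1-[3,4-bis(benzyloxy)phenyl]prop-2-yn-1-ol | C#C[C@@H](O)c1ccc(OCc2ccccc2)c(OCc2ccccc2)c1 | intermediate
5 | 3,5-bis(benzyloxy)phenol | Oc1cc(OCc2ccccc2)cc(OCc2ccccc2)c1 | starting material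
6 | (S)-1-[3,4-bis(benzyloxy)phenyl]prop-2-yn-1-yl 3,5-bis(benzyloxy)phenyl ether | C#C[C@H](Oc1cc(OCc2ccccc2)cc(OCc2ccccc2)c1)c1ccc(OCc2ccccc2)c(OCc2ccccc2)c1 | intermediate
7 | α-oxo gold carbene, [(Me4tBuXPhos)Au=CH–C(=O)–CH(OAr)Ar']+ NTf2−, with the C2 centre as in 6 | O=C(C=[Au][P+](C(C)(C)C)(C(C)(C)C)c1c(C)c(C)c(C)c(C)c1-c1c(C(C)C)cc(C(C)C)cc1C(C)C)[C@H](Oc1cc(OCc2ccccc2)cc(OCc2ccccc2)c1)c1ccc(OCc2ccccc2)c(OCc2ccccc2)c1.O=S(=O)([N-]S(=O)(=O)C(F)(F)F)C(F)(F)F | intermediate (not isolated)
8 | (2R)-5,7-bis(benzyloxy)-2-[3,4-bis(benzyloxy)phenyl]chroman-3-one | O=C1Cc2c(OCc3ccccc3)cc(OCc3ccccc3)cc2O[C@@H]1c1ccc(OCc2ccccc2)c(OCc2ccccc2)c1 | intermediate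
9 | 4-(benzyloxy)benzoyl chloride | O=C(Cl)c1ccc(OCc2ccccc2)cc1 | starting material
10 | lithium (2R,3R)-5,7-bis(benzyloxy)-2-[3,4-bis(benzyloxy)phenyl]chroman-3-olate | [Li+].[O-][C@@H]1Cc2c(OCc3ccccc3)cc(OCc3ccccc3)cc2O[C@@H]1c1ccc(OCc2ccccc2)c(OCc2ccccc2)c1 | intermediate (not isolated)
11 | (2R,3R)-5,7-bis(benzyloxy)-2-[3,4-bis(benzyloxy)phenyl]chroman-3-yl 4-(benzyloxy)benzoate | O=C(O[C@@H]1Cc2c(OCc3ccccc3)cc(OCc3ccccc3)cc2O[C@@H]1c1ccc(OCc2ccccc2)c(OCc2ccccc2)c1)c1ccc(OCc2ccccc2)cc1 | intermediate
12 | epicatechin 3-O-p-hydroxybenzoate, (2R,3R) | O=C(O[C@@H]1Cc2c(O)cc(O)cc2O[C@@H]1c1ccc(O)c(O)c1)c1ccc(O)cc1 | target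

**Step count and risks**
Total steps: 5. Longest linear sequence: 5 steps (1 → 4 → 6 → 8 → 11 → 12); fragments 2, 5 and 9 are bought.

The three steps most likely to fail:

Step 3 (key step). The electron-rich ring A may add directly to the gold-activated alkyne before the oxidant does, giving a chromene. The carbene may instead be taken by ring B (a 2-indanone) or by a second N-oxide. The doubly activated C2–O bond may ionise, and the new ketone can epimerise at C2. The fallback sets out from 6 and uses the competing pathway on purpose. Monovalent gold without oxidant (Ph3PAuNTf2, CH2Cl2, rt) gives, by 6-endo hydroarylation that leaves C2 alone, (2S)-5,7-bis(benzyloxy)-2-[3,4-bis(benzyloxy)phenyl]-2H-chromene F3. Hydroboration (BH3·THF, 0 °C) places boron at C3 on the face anti to the aryl group, giving the alkylborane [(2S,3S)-5,7-bis(benzyloxy)-2-[3,4-bis(benzyloxy)phenyl]chroman-3-yl]borane F4. Oxidation (NaOH/H2O2) gives the 2,3-trans alcohol (2R,3S)-5,7-bis(benzyloxy)-2-[3,4-bis(benzyloxy)phenyl]chroman-3-ol F5. Dess–Martin periodinane (CH2Cl2, rt) then oxidises F5 to the ketone, and the fallback comes back to the route at 8.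

Step 2. The alkoxyphosphonium of a 3,4-dialkoxybenzylic, propargylic alcohol can ionise, which would erode the ee and allow C-alkylation of the phenol. The fallback sets out from 1 and makes that ionisation the mechanism. HC≡CMgBr (THF, 0 °C) gives the bromomagnesium alkoxide of racemic 1-[3,4-bis(benzyloxy)phenyl]prop-2-yn-1-ol F1, which is quenched in the flask with Ac2O to racemic 1-[3,4-bis(benzyloxy)phenyl]prop-2-yn-1-yl acetate F2. F2 and phenol 5 are joined by enantioconvergent propargylic etherification under monovalent copper catalysis (Cu(MeCN)4BF4, (R,R)-Ph-pybox [2,6-bis((4R)-4-phenyl-4,5-dihydrooxazol-2-yl)pyridine], i-Pr2NEt, MeOH, −20 °C) through a copper allenylidene. This replaces steps 1 and 2 and comes back at 6. Its own risk is C- rather than O-attack by the electron-rich phenol.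

Step 4. The basic hydride may enolise the ketone toward C2 and erode its configuration, and the hindered axial alkoxide may acylate slowly while residual hydride consumes 9. The fallback sets out from 8 and replaces substrate control by catalyst control with dynamic kinetic resolution. Asymmetric transfer hydrogenation with divalent ruthenium (RuCl[(R,R)-TsDPEN](p-cymene), HCO2H/Et3N 5:2, CH2Cl2, rt) reduces the ketone while C2 epimerises through the enol, giving (2R,3R)-5,7-bis(benzyloxy)-2-[3,4-bis(benzyloxy)phenyl]chroman-3-ol F6. This is not yet described for flavan-3-ones and is modelled on 2-aryl cycloalkanones and 3-aryl chroman-4-ones; it would also repair any loss of ee at C2 from steps 2 and 3. F6 is then acylated with 9 (pyridine, DMAP, CH2Cl2, rt), and the fallback comes back at 11.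

**Further compounds**
F1 | step 2 | bromomagnesium alkoxide of racemic 1-[3,4-bis(benzyloxy)phenyl]prop-2-yn-1-ol | Br[Mg]OC(C#C)c1ccc(OCc2ccccc2)c(OCc2ccccc2)c1
F2 | step 2 | racemic 1-[3,4-bis(benzyloxy)phenyl]prop-2-yn-1-yl acetate | CC(=O)OC(C#C)c1ccc(OCc2ccccc2)c(OCc2ccccc2)c1
F3 | step 3 | (2S)-5,7-bis(benzyloxy)-2-[3,4-bis(benzyloxy)phenyl]-2H-chromene | C1=Cc2c(OCc3ccccc3)cc(OCc3ccccc3)cc2O[C@@H]1c1ccc(OCc2ccccc2)c(OCc2ccccc2)c1
F4 | step 3 | [(2S,3S)-5,7-bis(benzyloxy)-2-[3,4-bis(benzyloxy)phenyl]chroman-3-yl]borane | B[C@H]1Cc2c(OCc3ccccc3)cc(OCc3ccccc3)cc2O[C@@H]1c1ccc(OCc2ccccc2)c(OCc2ccccc2)c1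
F5 | step 3 | (2R,3S)-5,7-bis(benzyloxy)-2-[3,4-bis(benzyloxy)phenyl]chroman-3-ol | O[C@H]1Cc2c(OCc3ccccc3)cc(OCc3ccccc3)cc2O[C@@H]1c1ccc(OCc2ccccc2)c(OCc2ccccc2)c1
F6 | step 4 | (2R,3R)-5,7-bis(benzyloxy)-2-[3,4-bis(benzyloxy)phenyl]chroman-3-ol | O[C@@H]1Cc2c(OCc3ccccc3)cc(OCc3ccccc3)cc2O[C@@H]1c1ccc(OCc2ccccc2)c(OCc2ccccc2)c1
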